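1. A small charge of Z, 24 mM, goes against 21.6 mM of X in alder, oak and ash, and you read them at 40 min. Alder gets its X and oak its Z by steady feed over 8.0 min; ash gets everything at once.

| setting | amber | ochre | teal | alder | oak | ash |
|---|---|---|---|---|---|---|
| Z | 24 mM | 34 mM | 53 mM | 24 mM | 24 mM (fed, over 8.0 min) | 24 mM |
| X | 21.6 mM | 21.6 mM | 21.6 mM | 21.6 mM (fed, over 8.0 min) | 21.6 mM | 21.6 mM |
| remark | run made earlier | run made earlier | run made earlier | all else is in the flask from the start; the feed brings no volume worth counting | all else is in the flask from the start; the feed brings no volume worth counting | everything together at the start |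
| time |  |  |  | 40 min | 40 min | 40 min |

- amber (time / min: G / %, E / %): 2.00: 52.0, 27.0; 4.00: 47.6, 36.2; 10.0: 40.2, 49.7; 25.0: 33.3, 61.2
- ochre (time / min: G / %, E / %): 3.00: 37.2, 46.5; 8.00: 31.0, 60.0; 15.0: 26.4, 67.1; 40.0: 21.3, 75.8
- teal (time / min: G / %, E / %): 5.00: 22.1, 69.3; 15.0: 17.3, 78.9; 25.0: 15.1, 81.9; 40.0: 12.9, 84.5

(scatter of a reading: 0.3 percentage points)

- percentages count the Z that a species holds: one E counts as two
- the numbers in the tables scatter with a standard deviation of 0.3 percentage points

- the flask that comes out highest in share of G in G plus E, or "all alike" when all lie within 1.5 percentage points (alder / oak / ash / all alike)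
- share of G in G plus E at the end, alder
- share of G in G plus E at the end, oak
- share of G in G plus E at the end, ash

2. Amber is ash's recipe, so read the flask there. What G and E do not hold is free Z: at 10.0 min, 2.42 mM.

3. Suppose the fast step stands in balance (a pre-equilibrium), each G taking one X and freeing one partner. Amber then reads 3.21 for the balance quotient, [G] times [G] over [Z] times [X].

4. When you come, reckon [Z] in alder, oak and ash as [G][G] over the product of 3.21 and [X]. In amber, E is still rising and G still falling at 25.0 min.

5. Leave the feeds alone. Amber held 27.0 % of its Z as E at 2.00 min, with X there from the start, and in this reckoning each G takes one X.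

6. The forecast, which I keep: oak highest, alder 20 %, oak 33 %, ash 31.5 %, since “G is a rapidly reversible store of Z”. Its numbers do not come from my quotient.

The flasks gave oak highest, with alder 23.7 %, oak 32.4 % and ash 30.7 %.

    Z + X ⇌ G + J (K = 3.20, k = 5.23 L mol⁻¹ s⁻¹)
    2 Z → E (k = 0.467 L mol⁻¹ s⁻¹)

In alder at the end, the step Z + X ⇌ G + J relaxed, both ways together, with a half-life of 0.110 min, short against the 40 min of the run. With alder's final G and X, the quotient gives [Z] = 0.598 mM, and the flask held 0.597 mM. A neighbour of alder charged with 6.0 mM of Z gives 0.248 mM by the same reckoning, and it held 0.249 mM.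

(All runs were computed on assumed constants; noise was put on by code.)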